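**Strategy.** The cyclopentane is opened at its most hindered bond, between the quaternary carbon C1 (CH3, CH2CH2CO2H) and C5 (CH–CH=CMe2), by an intramolecular type-I magnesium-ene reaction. The target shows the signature of that reaction: on the ring, the arm on C1 and the alkenyl group on C5 are cis. One operation closes the five-membered ring from an acyclic chain, creates C1 and C5 with this relationship, generates the isobutenyl group by allylic transposition and leaves a C–Mg bond that oxirane extends to the three-carbon arm. The precursor is an acyclic allyl phenyl sulfide with an isopropenyl enophile and the C2/C3 stereocentres already set by an enantioselective ester-enolate Claisen rearrangement.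

Key step: step 8

Remark: ring positions of the target are used for all intermediates: C1 = quaternary carbon, C2 = CH–CH2OAr, C3 = CH–CH3, C4 = CH2, C5 = CH–CH=CMe2.
Assumption: the (R,R)-diazaborolidine controller of step 4 is taken to deliver the (2R,3R) acid; should it deliver the antipode, the (S,S)-controller is used with no other change.

**Step 1**
Reactants: 1 2-{[tert-butyl(dimethyl)silyl]oxy}acetaldehyde; 2 ethyl 2-(triphenyl-λ5-phosphanylidene)propanoate
Product: 3 ethyl (2E)-4-{[tert-butyl(dimethyl)silyl]oxy}-2-methylbut-2-enoate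
Conditions: CH2Cl2, rt
Reagents that add atoms: none
Why: Wittig olefination with a stabilised α-branched ylide should give the (E)-trisubstituted enoate, the geometry that later places CH2OTBS pseudo-equatorial in the Claisen transition state.

**Step 2**
Reactants: 3 ethyl (2E)-4-{[tert-butyl(dimethyl)silyl]oxy}-2-methylbut-2-enoate
Product: 4 (2E)-4-{[tert-butyl(dimethyl)silyl]oxy}-2-methylbut-2-en-1-ol
Conditions: DIBAL-H (2.2 equiv), CH2Cl2, −78 °C; Rochelle salt work-up
Reagents that add atoms: none
Why: Hydride reduction of the conjugated ester with DIBAL-H proceeds 1,2 to the allylic alcohol and should leave the alkene geometry and the silyl ether untouched.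

**Step 3**
Reactants: 4 (2E)-4-{[tert-butyl(dimethyl)silyl]oxy}-2-methylbut-2-en-1-ol
Product: 5 (2E)-4-{[tert-butyl(dimethyl)silyl]oxy}-2-methylbut-2-en-1-yl propanoate
Conditions: EtCOCl, Et3N, DMAP (cat.), CH2Cl2, 0 °C
Reagents that add atoms: propanoyl chloride, CCC(=O)Cl
Why: DMAP-catalysed acylation (nucleophilic acyl substitution) of the primary allylic alcohol installs the propanoate needed for the ester-enolate Claisen rearrangement.

**Step 4**
Reactants: 5 (2E)-4-{[tert-butyl(dimethyl)silyl]oxy}-2-methylbut-2-en-1-yl propanoate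
Product: 8 (2R,3R)-3-({[tert-butyl(dimethyl)silyl]oxy}methyl)-2,4-dimethylpent-4-enoic acid, via boron enolate 6 (not isolated), via diazaborolidinyl carboxylate 7 (not isolated)
Conditions: N,N'-[(1R,2R)-1,2-diphenylethane-1,2-diyl]bis[3,5-bis(trifluoromethyl)benzenesulfonamide], BBr3, CH2Cl2, then evaporation (gives the bromodiazaborolidine); 5, i-Pr2NEt, CH2Cl2, −78 °C; −20 °C, 14 d; aqueous work-up
Reagents that add atoms: none
Why: Enantioselective Ireland–Claisen rearrangement of a chiral boron enolate: soft enolisation with i-Pr2NEt in CH2Cl2 should give the enolate with methyl cis to O–B, whose chair [3,3] transition state with the (E)-allyl unit carries methyl and CH2OTBS pseudo-equatorial and so gives the 2,3-syn acid, while the C2-symmetric diazaborolidine selects the enolate face and fixes both new stereocentres (ring C3 and C2).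

**Step 5**
Reactants: 8 (2R,3R)-3-({[tert-butyl(dimethyl)silyl]oxy}methyl)-2,4-dimethylpent-4-enoic acid
Product: 9 (2R,3R)-3-({[tert-butyl(dimethyl)silyl]oxy}methyl)-2,4-dimethylpent-4-en-1-ol
Conditions: LiAlH4, Et2O, 0 °C
Reagents that add atoms: none
Why: Hydride reduction of the carboxylic acid to the primary alcohol removes the only acidic α-hydrogen, so that neither stereocentre can epimerise afterwards.

**Step 6**
Reactants: 9 (2R,3R)-3-({[tert-butyl(dimethyl)silyl]oxy}methyl)-2,4-dimethylpent-4-en-1-ol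
Product: 10 tert-butyl{[(2R,3R)-4-iodo-3-methyl-2-(prop-1-en-2-yl)butyl]oxy}dimethylsilane
Conditions: I2, PPh3, imidazole, CH2Cl2, 0 °C to rt
Reagents that add atoms: iodine, II
Why: Appel-type iodination replaces the primary hydroxyl by iodide through SN2 at an alkoxyphosphonium ion, at a carbon that is not stereogenic.

**Step 7**
Reactants: 10 tert-butyl{[(2R,3R)-4-iodo-3-methyl-2-(prop-1-en-2-yl)butyl]oxy}dimethylsilane; 11 (3-methylbut-2-en-1-yl)(phenyl)sulfane
Product: 13 tert-butyl{[(2R,3S)-3,7-dimethyl-5-(phenylsulfanyl)-2-(prop-1-en-2-yl)oct-6-en-1-yl]oxy}dimethylsilane (both C5 epimers), via [3-methyl-1-(phenylsulfanyl)but-2-en-1-yl]lithium 12 (not isolated)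
Conditions: 11, n-BuLi, TMEDA, THF, −78 to −30 °C; then 10, DMPU, −78 to 0 °C
Reagents that add atoms: none
Why: Biellmann coupling: the sulfur-stabilised allyl anion should be alkylated at its α-carbon (the γ-carbon is fully substituted) by the primary iodide, which joins ring C4 to C5; the new C–S stereocentre is erased in the next step.

**Step 8**
Reactants: 13 tert-butyl{[(2R,3S)-3,7-dimethyl-5-(phenylsulfanyl)-2-(prop-1-en-2-yl)oct-6-en-1-yl]oxy}dimethylsilane
Product: 18 3-[(1R,2R,3S,5S)-2-({[tert-butyl(dimethyl)silyl]oxy}methyl)-1,3-dimethyl-5-(2-methylprop-1-en-1-yl)cyclopentyl]propyl acetate, via allyllithium 14 (not isolated), via allylmagnesium bromide 15 (not isolated), via cyclopentylmethylmagnesium bromide 16 (not isolated), via bromomagnesium alkoxide 17 (not isolated)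
Conditions: LiDBB (2.2 equiv), THF, −78 °C; MgBr2·OEt2, −78 °C to rt; 65 °C; 0 °C, CuBr·SMe2 (cat.), oxirane (excess); Ac2O (excess), DMAP (cat.), 0 °C to rt
Reagents that add atoms: oxirane, C1CO1; acetic anhydride, CC(=O)OC(C)=O
Why: Reductive cleavage of the allylic C–S bond and transmetalation give a fluxional allylmagnesium bromide whose CMe2-metalated tautomer undergoes an intramolecular type-I magnesium-ene reaction (closest known type: cyclisation of 2-alkenylmagnesium halides onto 1,1-disubstituted alkenes, also when generated from allyl phenyl sulfides), in which C5 adds to the internal carbon of the isopropenyl group through a six-membered Mg–C–C=C···C=C array while magnesium passes to the terminal CH2. The ring closes in the 5-exo sense at the only allyl terminus that can reach the alkene (the other tautomer could only give seven- or eight-membered rings), and the allylic transposition leaves the 2-methylprop-1-enyl group on C5. The quaternary C1 is set by the topology of the ene reaction, which is suprafacial on both partners and so places CH2MgBr cis to the alkenyl group on C5. C5 is set by the resident stereocentres: in the chair-like transition state CH2OTBS on C2 and methyl on C3, which are trans, are both pseudo-equatorial, and this puts the alkenyl group cis to the C3 methyl and trans to the C2 substituent. The step needs this facial selectivity and the kinetic cis mode, which the two reinforcing substituents and the lowest workable temperature should secure, and it needs reaction through the less populated tertiary tautomer, which is the main risk. The neopentyl-type primary Grignard reagent then opens oxirane under copper catalysis, which completes the three-carbon arm, and the alkoxide is acetylated in the same flask so that the two oxygens stay distinguishable.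

**Step 9**
Reactants: 18 3-[(1R,2R,3S,5S)-2-({[tert-butyl(dimethyl)silyl]oxy}methyl)-1,3-dimethyl-5-(2-methylprop-1-en-1-yl)cyclopentyl]propyl acetate
Product: 19 3-[(1R,2R,3S,5S)-2-(hydroxymethyl)-1,3-dimethyl-5-(2-methylprop-1-en-1-yl)cyclopentyl]propyl acetate
Conditions: HF·pyridine, pyridine, THF, 0 °C to rt
Reagents that add atoms: none
Why: Fluoride-induced desilylation cleaves the Si–O bond under buffered conditions that should leave the acetate and both alkenes intact.

**Step 10**
Reactants: 19 3-[(1R,2R,3S,5S)-2-(hydroxymethyl)-1,3-dimethyl-5-(2-methylprop-1-en-1-yl)cyclopentyl]propyl acetate; 20 2,4-dihydroxybenzaldehyde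
Product: 21 3-[(1R,2R,3S,5S)-2-[(4-formyl-3-hydroxyphenoxy)methyl]-1,3-dimethyl-5-(2-methylprop-1-en-1-yl)cyclopentyl]propyl acetate
Conditions: PPh3, DIAD, THF, 0 °C to rt
Reagents that add atoms: none
Why: Mitsunobu etherification: the 4-OH is the more acidic phenol and is not held in the hydrogen bond to the formyl group, so it should be alkylated selectively by the activated primary alcohol (SN2 at CH2, no stereocentre involved).

**Step 11**
Reactants: 21 3-[(1R,2R,3S,5S)-2-[(4-formyl-3-hydroxyphenoxy)methyl]-1,3-dimethyl-5-(2-methylprop-1-en-1-yl)cyclopentyl]propyl acetate; 22 ethyl 2-(triphenyl-λ5-phosphanylidene)acetate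
Product: 24 3-[(1R,2R,3S,5S)-1,3-dimethyl-5-(2-methylprop-1-en-1-yl)-2-{[(2-oxo-2H-chromen-7-yl)oxy]methyl}cyclopentyl]propyl acetate, via ethyl (E)-2-hydroxycinnamate 23 (not isolated)
Conditions: PhNEt2, reflux (about 215 °C)
Reagents that add atoms: none
Why: Wittig olefination of the salicylaldehyde followed by thermal E to Z isomerisation and lactonisation onto the ortho phenol builds the 2H-chromen-2-one ring (classical coumarin annulation).

**Step 12**
Reactants: 24 3-[(1R,2R,3S,5S)-1,3-dimethyl-5-(2-methylprop-1-en-1-yl)-2-{[(2-oxo-2H-chromen-7-yl)oxy]methyl}cyclopentyl]propyl acetate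
Product: 25 3-[(1R,2R,3S,5S)-1,3-dimethyl-5-(2-methylprop-1-en-1-yl)-2-{[(2-oxo-2H-chromen-7-yl)oxy]methyl}cyclopentyl]propan-1-ol
Conditions: K2CO3 (cat.), MeOH, 0 °C to rt; mildly acidic work-up
Reagents that add atoms: none
Why: Base-catalysed transesterification with methanol (Zemplén-type deacetylation) removes the acetate, and any methanolysis of the coumarin lactone should be reversed on acidic work-up.

**Step 13**
Reactants: 25 3-[(1R,2R,3S,5S)-1,3-dimethyl-5-(2-methylprop-1-en-1-yl)-2-{[(2-oxo-2H-chromen-7-yl)oxy]methyl}cyclopentyl]propan-1-ol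
Product: 27 ferulsinaic acid, 3-[(1R,2R,3S,5S)-1,3-dimethyl-5-(2-methylprop-1-en-1-yl)-2-{[(2-oxo-2H-chromen-7-yl)oxy]methyl}cyclopentyl]propanoic acid, via aldehyde 26 (not isolated)
Conditions: TEMPO (cat.), PhI(OAc)2 (2.2 equiv), MeCN/H2O, rt
Reagents that add atoms: water, O
Why: TEMPO-catalysed oxidation with a hypervalent iodine co-oxidant takes the primary alcohol through the aldehyde hydrate to the carboxylic acid under conditions that should not touch the trisubstituted alkene, the aryl ether or the coumarin.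

**Compound list**
1 | 2-{[tert-butyl(dimethyl)silyl]oxy}acetaldehyde | CC(C)(C)[Si](C)(C)OCC=O | starting material
2 | ethyl 2-(triphenyl-λ5-phosphanylidene)propanoate | CCOC(=O)C(C)=P(c1ccccc1)(c1ccccc1)c1ccccc1 | starting material
3 | ethyl (2E)-4-{[tert-butyl(dimethyl)silyl]oxy}-2-methylbut-2-enoate | CCOC(=O)/C(C)=C/CO[Si](C)(C)C(C)(C)C | intermediate
4 | (2E)-4-{[tert-butyl(dimethyl)silyl]oxy}-2-methylbut-2-en-1-ol | OC/C(C)=C/CO[Si](C)(C)C(C)(C)C | intermediate
5 | (2E)-4-{[tert-butyl(dimethyl)silyl]oxy}-2-methylbut-2-en-1-yl propanoate | CCC(=O)OC/C(C)=C/CO[Si](C)(C)C(C)(C)C | intermediate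
6 | boron enolate of 5, O-[(4R,5R)-1,3-bis{[3,5-bis(trifluoromethyl)phenyl]sulfonyl}-4,5-diphenyl-1,3,2-diazaborolidin-2-yl] ketene acetal with methyl cis to O–B | C/C=C(/OC/C(C)=C/CO[Si](C)(C)C(C)(C)C)OB1N(S(=O)(=O)c2cc(cc(c2)C(F)(F)F)C(F)(F)F)[C@H](c2ccccc2)[C@@H](c2ccccc2)N1S(=O)(=O)c1cc(cc(c1)C(F)(F)F)C(F)(F)F | intermediate
7 | (4R,5R)-diazaborolidin-2-yl (2R,3R)-3-({[tert-butyl(dimethyl)silyl]oxy}methyl)-2,4-dimethylpent-4-enoate | O=C(OB1N(S(=O)(=O)c2cc(cc(c2)C(F)(F)F)C(F)(F)F)[C@H](c2ccccc2)[C@@H](c2ccccc2)N1S(=O)(=O)c1cc(cc(c1)C(F)(F)F)C(F)(F)F)[C@H](C)[C@@H](CO[Si](C)(C)C(C)(C)C)C(C)=C | intermediate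
8 | (2R,3R)-3-({[tert-butyl(dimethyl)silyl]oxy}methyl)-2,4-dimethylpent-4-enoic acid | OC(=O)[C@H](C)[C@@H](CO[Si](C)(C)C(C)(C)C)C(C)=C | intermediate
9 | (2R,3R)-3-({[tert-butyl(dimethyl)silyl]oxy}methyl)-2,4-dimethylpent-4-en-1-ol | OC[C@H](C)[C@@H](CO[Si](C)(C)C(C)(C)C)C(C)=C | intermediate
10 | tert-butyl{[(2R,3R)-4-iodo-3-methyl-2-(prop-1-en-2-yl)butyl]oxy}dimethylsilane | IC[C@H](C)[C@@H](CO[Si](C)(C)C(C)(C)C)C(C)=C | intermediate
11 | (3-methylbut-2-en-1-yl)(phenyl)sulfane (prenyl phenyl sulfide) | CC(C)=CCSc1ccccc1 | starting material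
12 | [3-methyl-1-(phenylsulfanyl)but-2-en-1-yl]lithium | [Li]C(Sc1ccccc1)C=C(C)C | intermediate
13 | tert-butyl{[(2R,3S)-3,7-dimethyl-5-(phenylsulfanyl)-2-(prop-1-en-2-yl)oct-6-en-1-yl]oxy}dimethylsilane (both C5 epimers) | CC(C)=CC(Sc1ccccc1)C[C@H](C)[C@@H](CO[Si](C)(C)C(C)(C)C)C(C)=C | intermediate
14 | allyllithium from 13 (C5-lithio form drawn) | CC(C)=CC([Li])C[C@H](C)[C@@H](CO[Si](C)(C)C(C)(C)C)C(C)=C | intermediate
15 | allylmagnesium bromide from 14 (C5-magnesio tautomer drawn) | CC(C)=CC([Mg]Br)C[C@H](C)[C@@H](CO[Si](C)(C)C(C)(C)C)C(C)=C | intermediate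
16 | {[(1R,2R,3S,5S)-2-({[tert-butyl(dimethyl)silyl]oxy}methyl)-1,3-dimethyl-5-(2-methylprop-1-en-1-yl)cyclopentyl]methyl}magnesium bromide | CC(C)=C[C@@H]1C[C@H](C)[C@@H](CO[Si](C)(C)C(C)(C)C)[C@]1(C)C[Mg]Br | intermediate
17 | bromomagnesium 3-[(1R,2R,3S,5S)-2-({[tert-butyl(dimethyl)silyl]oxy}methyl)-1,3-dimethyl-5-(2-methylprop-1-en-1-yl)cyclopentyl]propan-1-olate | CC(C)=C[C@@H]1C[C@H](C)[C@@H](CO[Si](C)(C)C(C)(C)C)[C@]1(C)CCCO[Mg]Br | intermediate
18 | 3-[(1R,2R,3S,5S)-2-({[tert-butyl(dimethyl)silyl]oxy}methyl)-1,3-dimethyl-5-(2-methylprop-1-en-1-yl)cyclopentyl]propyl acetate | CC(C)=C[C@@H]1C[C@H](C)[C@@H](CO[Si](C)(C)C(C)(C)C)[C@]1(C)CCCOC(C)=O | intermediate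
19 | 3-[(1R,2R,3S,5S)-2-(hydroxymethyl)-1,3-dimethyl-5-(2-methylprop-1-en-1-yl)cyclopentyl]propyl acetate | CC(C)=C[C@@H]1C[C@H](C)[C@@H](CO)[C@]1(C)CCCOC(C)=O | intermediate
20 | 2,4-dihydroxybenzaldehyde | O=Cc1ccc(O)cc1O | starting material
21 | 3-[(1R,2R,3S,5S)-2-[(4-formyl-3-hydroxyphenoxy)methyl]-1,3-dimethyl-5-(2-methylprop-1-en-1-yl)cyclopentyl]propyl acetate | CC(C)=C[C@@H]1C[C@H](C)[C@@H](COc2ccc(C=O)c(O)c2)[C@]1(C)CCCOC(C)=O | intermediate
22 | ethyl 2-(triphenyl-λ5-phosphanylidene)acetate | CCOC(=O)C=P(c1ccccc1)(c1ccccc1)c1ccccc1 | starting material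
23 | ethyl (2E)-3-[4-({(1R,2R,3S,5S)-2-[3-(acetyloxy)propyl]-2,5-dimethyl-3-(2-methylprop-1-en-1-yl)cyclopentyl}methoxy)-2-hydroxyphenyl]prop-2-enoate (cyclopentane numbered here from the carbon that bears CH2OAr) | CC(C)=C[C@@H]1C[C@H](C)[C@@H](COc2ccc(/C=C/C(=O)OCC)c(O)c2)[C@]1(C)CCCOC(C)=O | intermediate
24 | 3-[(1R,2R,3S,5S)-1,3-dimethyl-5-(2-methylprop-1-en-1-yl)-2-{[(2-oxo-2H-chromen-7-yl)oxy]methyl}cyclopentyl]propyl acetate | CC(C)=C[C@@H]1C[C@H](C)[C@@H](COc2ccc3ccc(=O)oc3c2)[C@]1(C)CCCOC(C)=O | intermediate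
25 | 3-[(1R,2R,3S,5S)-1,3-dimethyl-5-(2-methylprop-1-en-1-yl)-2-{[(2-oxo-2H-chromen-7-yl)oxy]methyl}cyclopentyl]propan-1-ol | CC(C)=C[C@@H]1C[C@H](C)[C@@H](COc2ccc3ccc(=O)oc3c2)[C@]1(C)CCCO | intermediate
26 | 3-[(1R,2R,3S,5S)-1,3-dimethyl-5-(2-methylprop-1-en-1-yl)-2-{[(2-oxo-2H-chromen-7-yl)oxy]methyl}cyclopentyl]propanal | CC(C)=C[C@@H]1C[C@H](C)[C@@H](COc2ccc3ccc(=O)oc3c2)[C@]1(C)CCC=O | intermediate
27 | ferulsinaic acid, 3-[(1R,2R,3S,5S)-1,3-dimethyl-5-(2-methylprop-1-en-1-yl)-2-{[(2-oxo-2H-chromen-7-yl)oxy]methyl}cyclopentyl]propanoic acid | CC(C)=C[C@@H]1C[C@H](C)[C@@H](COc2ccc3ccc(=O)oc3c2)[C@]1(C)CCC(=O)O | target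

**Totals.** Total step count: 13. Longest linear sequence: 13 steps (1 to 27).

**Steps most likely to fail**

Step 8. The ene reaction has to run through the minor allylmagnesium tautomer that carries magnesium on the CMe2 terminus. If that is slow, protonation of the allyl metal or reversible ring closure at the higher temperature needed would erode conversion and cis selectivity. The fallback sets out from iodide 10 and moves the metal to a primary carbon. Alkylation of lithiated allyl phenyl sulfide (n-BuLi, TMEDA, THF) in place of 11 should give tert-butyldimethyl{[(2R,3S)-3-methyl-5-(phenylsulfanyl)-2-(prop-1-en-2-yl)hept-6-en-1-yl]oxy}silane F1. The conditions of step 8 then should give 3-[(1R,2R,3S,5S)-2-({[tert-butyl(dimethyl)silyl]oxy}methyl)-5-ethenyl-1,3-dimethylcyclopentyl]propyl acetate F2 by the standard type-I ene mode. Olefin cross-metathesis of its vinyl group with 2-methylbut-2-ene (second-generation Ru benzylidene catalyst, CH2Cl2, 40 °C) installs the 2-methylprop-1-enyl group and comes back to the route at 18.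

Step 4. Rearrangement of the hindered boron enolate may be slow or incomplete, and loss of enolate geometry or of facial control would lower the syn and enantiomeric purity of the acid. The fallback sets out from ester 5 and separates relative from absolute control. The rearrangement is run through the trimethylsilyl ketene acetal of 5 F3 (LDA, THF/DMPU, −78 °C, TMSCl; then rt), which has methyl cis to OSi and should give the same 2,3-syn acid as a racemate, that is 8 together with its enantiomer (2S,3S)-3-({[tert-butyl(dimethyl)silyl]oxy}methyl)-2,4-dimethylpent-4-enoic acid F4. Esterification with (R)-pantolactone (DCC, DMAP) gives two diastereomeric esters, the (3R)-4,4-dimethyl-2-oxooxolan-3-yl ester of 8 F5 and the (3R)-4,4-dimethyl-2-oxooxolan-3-yl ester of the (2S,3S) acid F6. F5 is separated by chromatography and cleaved with LiOH/H2O2, which comes back to the route at 8.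

Step 10. The β-branched, neopentyl-like alcohol may convert poorly under Mitsunobu conditions, and alkylation at the 2-OH may compete. The fallback sets out from alcohol 19 and forms the aryl ether by Pd-catalysed C–O cross-coupling with 7-bromo-2H-chromen-2-one (tBuBrettPhos Pd G3, Cs2CO3, toluene, 80 °C). The coumarin is then already in place, the fallback comes back to the route at 24, and step 11 is not needed; no compound outside the list is made (F0).

**Further compounds**
F1 | step 8 | tert-butyldimethyl{[(2R,3S)-3-methyl-5-(phenylsulfanyl)-2-(prop-1-en-2-yl)hept-6-en-1-yl]oxy}silane (both C5 epimers) | C=CC(Sc1ccccc1)C[C@H](C)[C@@H](CO[Si](C)(C)C(C)(C)C)C(C)=C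
F2 | step 8 | 3-[(1R,2R,3S,5S)-2-({[tert-butyl(dimethyl)silyl]oxy}methyl)-5-ethenyl-1,3-dimethylcyclopentyl]propyl acetate | C=C[C@@H]1C[C@H](C)[C@@H](CO[Si](C)(C)C(C)(C)C)[C@]1(C)CCCOC(C)=O
F3 | step 4 | trimethylsilyl ketene acetal of 5 (methyl cis to OSiMe3) | C/C=C(/OC/C(C)=C/CO[Si](C)(C)C(C)(C)C)O[Si](C)(C)C
F4 | step 4 | (2S,3S)-3-({[tert-butyl(dimethyl)silyl]oxy}methyl)-2,4-dimethylpent-4-enoic acid | OC(=O)[C@@H](C)[C@H](CO[Si](C)(C)C(C)(C)C)C(C)=C
F5 | step 4 | (3R)-4,4-dimethyl-2-oxooxolan-3-yl (2R,3R)-3-({[tert-butyl(dimethyl)silyl]oxy}methyl)-2,4-dimethylpent-4-enoate | O=C(O[C@H]1C(=O)OCC1(C)C)[C@H](C)[C@@H](CO[Si](C)(C)C(C)(C)C)C(C)=C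
F6 | step 4 | (3R)-4,4-dimethyl-2-oxooxolan-3-yl (2S,3S)-3-({[tert-butyl(dimethyl)silyl]oxy}methyl)-2,4-dimethylpent-4-enoate | O=C(O[C@H]1C(=O)OCC1(C)C)[C@@H](C)[C@H](CO[Si](C)(C)C(C)(C)C)C(C)=C
F0 | step 10 | none | none
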